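The rate constants come from no measurement.

Begin at the end.

    pre-initiator ⇌ initiator (K1 = 0.36, k1 = 0.65 /h)
    free monomer + living end → monomer in chains + living end, rate k2*[living end]*[free monomer] (k2 = 2.2 /M/h)
    free monomer + initiator → living end + monomer in chains (k3 = 0.056 /M/h)

free monomer 0.20 M (fed, over 50 h); pre-initiator 10 mM; time 10 d

* average number of monomer units in a chain (chains begun, living or dead) at 10 d
* part of the free monomer that has reacted at 10 d

- the average divides the monomer in chains by the number of chains begun, living and dead together
- run time (flask): 10 d

1. Our reckoning first. The relaxation half-life of step one, 0.282 h, is far shorter than the feed, so in the flask the initiator keeps a share f = 26.5% of what has not yet become living ends. The scheme has no ending step, so chains begun equal c(living end).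

2. Growing and starting both carry c(free monomer), which cancels in their ratio. We call S = k2/(k3·f) = 148 the ladder number. With x = c(living end)/c(pre-initiator charged), c(monomer in chains) = c(pre-initiator charged)·[x + S·(−ln(1 − x) − x)] as long as the share f holds, and dp is this divided by c(living end).

3. Free monomer is the limiting reagent, so the curve stops where that expression reaches the charge. Expanding the logarithm gives x = 0.519 at first and 0.427 corrected. The level of c(living end) is 4.27 mM, and dp there is 46.9.

4. During the feed c(living end) rises with the square of time, from the starting rate constant 1.48 × 10⁻⁴ /h, and reaches 0.741 mM at 50 h.

5. Afterwards we draw a hyperbolic tangent from mid-feed towards the level, with time scale 144 h. Its knee lies near 7.04 d.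

6. At 10 d this gives 3.86 mM, so x = 0.386, dp 40.1 and c 77.3%.

7. The forecast stands lower than our reckoning, at dp 37 and c 67%, with “roughly 0.134 M sits in those chains”.

8. The flask gives dp 36.7 and c 66.2%, so the forecast held, and our curve ran ahead of the simulated c(living end), 0.00361 M at 10.0 d. That simulated value in the ladder gives x = 0.361 and dp 36.6. A neighbouring flask has 0.0025 M of pre-initiator and the same ladder number. Its simulated c(living end), 0.00109 M, gives x = 0.436 and dp 47.4. That neighbouring flask itself gives c 26.0% and dp 47.7.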